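## Retrosynthetic overview

1. The dihydropyranone is the only ring and is closed last, by lactonisation of a (Z)-5-hydroxy-2-enoate. All four C–O bonds (C5, C7, C9, C11) come from C–B bonds in one stereoretentive oxidation, so no protecting groups are needed.
2. C5–C6 and C3–C4 (key step): a three-component, palladium-induced 1,2-metallate shift. It joins the primary boron of a C15 tetraboronate, vinyllithium (C4–C5) and ethyl (Z)-3-iodoacrylate (C1–C3), and it sets C5.
3. C7 comes from catalyst-controlled diboration of a terminal alkene. C9–C10 comes from a lithiation–borylation 1,2-shift with a butenyl carbenoid, which sets C9. C11 comes from diboration of undec-1-ene.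
4. Undec-1-ene comes from a copper-catalysed C7 + C4 alkyl–alkyl coupling.

Conventions: the chain is numbered as in the target (C1 = lactone carbonyl, C5 = ring CH–O, C20 = terminal CH3). Bpin = 4,4,5,5-tetramethyl-1,3,2-dioxaborolan-2-yl. TIB = 2,4,6-triisopropylbenzoyl.

Assumption: the antipode named for each chiral ligand is the one taken to give the drawn configuration; both antipodes are available, so the mirror-image ligand is used if the sense of induction proves to be the reverse.

## Route

Step 1
Reactants: 1 1-bromoheptane; 2 but-3-enylmagnesium bromide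
Product: 3 undec-1-ene
Conditions: Li2CuCl4 (3 mol %), NMP (4 equiv), THF, 0 °C to rt, 2 h
Reagents that add atoms: none
Why: Copper-catalysed Kochi-type sp3–sp3 cross-coupling of a primary alkyl bromide and a primary Grignard reagent is fast and high-yielding with NMP as co-solvent, leaves the terminal alkene untouched and creates no stereocentre.

Step 2
Reactants: 3 undec-1-ene
Product: 4 (2S)-1,2-bis(Bpin)undecane
Conditions: B2pin2 (1.05 equiv), Pt(dba)3 (1 mol %), (S,S)-TADDOL-derived phenylphosphonite bearing 3,5-diisopropylphenyl groups (1.2 mol %), THF, 60 °C, 6 h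
Reagents that add atoms: bis(pinacolato)diboron, CC1(C)OB(OC1(C)C)B1OC(C)(C)C(C)(C)O1
Why: Enantioselective platinum-catalysed syn-diboration of a terminal alkene, in which the phosphonite-bound bis(boryl)platinum complex inserts one face of the unbranched 1-alkene and thereby sets C11 (about 95:5 er is usual for this substrate class).

Step 3
Reactants: 5 but-3-en-1-ol
Product: 6 but-3-enyl 2,4,6-triisopropylbenzoate
Conditions: 2,4,6-triisopropylbenzoic acid, PPh3, DIAD, THF, 0 °C to rt
Reagents that add atoms: 2,4,6-triisopropylbenzoic acid, CC(C)c1cc(C(C)C)c(C(=O)O)c(C(C)C)c1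
Why: Mitsunobu esterification, in which the hindered carboxylate attacks the activated primary carbon so that the crowding around its own carbonyl group does not matter; no stereocentre is formed.

Step 4
Reactants: 6 but-3-enyl 2,4,6-triisopropylbenzoate; 4 (2S)-1,2-bis(Bpin)undecane
Product: 9 (4R,6R)-4,6-bis(Bpin)pentadec-1-ene, via lithiated benzoate 7 (not isolated), via boronate complex 8 (not isolated)
Conditions: 6 (1.3 equiv), s-BuLi (1.25 equiv), (+)-sparteine (1.3 equiv), Et2O, −78 °C, 5 h; then 4 (1.0 equiv), −78 °C, 2 h; then reflux, 16 h; aqueous work-up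
Reagents that add atoms: s-butyllithium, [Li]C(C)CC (supplies only the lithium of 7 and 8)
Why: Lithiation–borylation: (+)-sparteine-directed deprotonation gives the configurationally stable (R)-carbenoid 7, which binds with retention only to the unhindered primary boron of 4, and on warming C10 undergoes a stereospecific Matteson-type 1,2-shift from boron to carbon with inversion and loss of the benzoate, which forms C9–C10 and sets C9 by reagent control (9,11-syn).

Step 5
Reactants: 9 (4R,6R)-4,6-bis(Bpin)pentadec-1-ene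
Product: 10 (2R,4S,6R)-1,2,4,6-tetrakis(Bpin)pentadecane
Conditions: B2pin2 (1.1 equiv), Pt(dba)3 (3 mol %), (R,R)-TADDOL-derived phenylphosphonite bearing 3,5-diisopropylphenyl groups (3.6 mol %), THF, 60 °C, 12 h
Reagents that add atoms: bis(pinacolato)diboron, CC1(C)OB(OC1(C)C)B1OC(C)(C)C(C)(C)O1
Why: Catalyst-controlled platinum-catalysed alkene diboration as in step 2 but with the mirror-image ligand, which overrides the weak bias of the remote C9 boronate and sets C7 anti to C9 while the existing boronates stay inert.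

Step 6
Reactants: 10 (2R,4S,6R)-1,2,4,6-tetrakis(Bpin)pentadecane; 11 iodoethene; 12 ethyl (Z)-3-iodoacrylate
Product: 15 ethyl (2Z,5R,7S,9R,11R)-5,7,9,11-tetrakis(Bpin)icos-2-enoate, via vinyllithium 13 (not isolated), via vinyl boronate complex 14 (not isolated)
Conditions: 11 (1.05 equiv), n-BuLi (1.0 equiv), Et2O–pentane, −78 °C; 10 (1.0 equiv), Et2O, −78 to 0 °C; evaporate under high vacuum; Pd(OAc)2 (3 mol %), (Rp,Rp)-MandyPhos [2,2'-bis(α-dimethylaminobenzyl)-1,1'-bis(di-3,5-xylylphosphino)ferrocene] (3.6 mol %), KOTf (2 equiv), 12 (1.2 equiv), THF, 40 °C, 16 h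
Reagents that add atoms: n-butyllithium, [Li]CCCC (supplies only the lithium of 13 and 14)
Why: Proposed new method: a catalyst-controlled conjunctive cross-coupling of a polyboronate with a β-iodoacrylate, in which vinyllithium adds only to the unhindered primary boron of 10 (as sp2 organolithiums do with vicinal bis(boronates)), oxidative addition of 12 to zerovalent palladium occurs with retention, KOTf removes iodide as KI so that the cationic, ester-chelated (Z)-alkenylpalladium can bind the vinyl group of 14 and trigger an anti 1,2-shift of C6 from boron to the α-carbon (new C5–C6 bond, C5 fixed by the ligand pocket, about 95:5 expected), and reductive elimination then joins C4 to C3 with the Z geometry kept; the closest known reaction type is the enantioselective palladium-catalysed three-component conjunctive coupling of simple alkyl- or arylboronates, vinyllithium and aryl or alkenyl triflates or bromides, which has not been shown with a tetraboronate as the migrating group or with a β-haloacrylate as the electrophile.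

Step 7
Reactants: 15 ethyl (2Z,5R,7S,9R,11R)-5,7,9,11-tetrakis(Bpin)icos-2-enoate
Product: 17 (6S)-6-[(2S,4R,6R)-2,4,6-trihydroxypentadecyl]-5,6-dihydro-2H-pyran-2-one, via tetraol ester 16 (not isolated)
Conditions: NaBO3·4H2O (20 equiv), THF–H2O 1:1, rt, 12 h; extraction, MeOH co-evaporation; then PPTS (10 mol %), toluene, 50 °C
Reagents that add atoms: sodium perborate, [Na+].[Na+].O[B-]1(O)OO[B-](O)(O)OO1
Why: Peroxide oxidation of alkylboronates proceeds by a stereoretentive boron-to-oxygen 1,2-shift, so all four carbinol centres are delivered unchanged under conditions mild enough for an enoate, and the Z geometry then lets only the C5 hydroxyl reach the ester, so acid-catalysed lactonisation (transesterification) closes the six-membered ring.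

## Compound list

1 | 1-bromoheptane | CCCCCCCBr | starting material
2 | but-3-enylmagnesium bromide | C=CCC[Mg]Br | starting material
3 | undec-1-ene | CCCCCCCCCC=C | intermediate
4 | (2S)-1,2-bis(Bpin)undecane | CCCCCCCCC[C@@H](B1OC(C)(C)C(C)(C)O1)CB1OC(C)(C)C(C)(C)O1 | intermediate
5 | but-3-en-1-ol | C=CCCO | starting material
6 | but-3-enyl 2,4,6-triisopropylbenzoate | C=CCCOC(=O)c1c(C(C)C)cc(C(C)C)cc1C(C)C | intermediate
7 | (R)-1-lithiobut-3-enyl 2,4,6-triisopropylbenzoate (sparteine-bound; not isolated) | [Li][C@H](CC=C)OC(=O)c1c(C(C)C)cc(C(C)C)cc1C(C)C | intermediate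
8 | lithium boronate complex of 7 at the primary boron of 4 (not isolated) | [Li+].CCCCCCCCC[C@@H](B1OC(C)(C)C(C)(C)O1)C[B-]1(OC(C)(C)C(C)(C)O1)[C@H](CC=C)OC(=O)c1c(C(C)C)cc(C(C)C)cc1C(C)C | intermediate
9 | (4R,6R)-4,6-bis(Bpin)pentadec-1-ene | CCCCCCCCC[C@@H](B1OC(C)(C)C(C)(C)O1)C[C@@H](B1OC(C)(C)C(C)(C)O1)CC=C | intermediate
10 | (2R,4S,6R)-1,2,4,6-tetrakis(Bpin)pentadecane | CCCCCCCCC[C@@H](B1OC(C)(C)C(C)(C)O1)C[C@@H](B1OC(C)(C)C(C)(C)O1)C[C@H](B1OC(C)(C)C(C)(C)O1)CB1OC(C)(C)C(C)(C)O1 | intermediate
11 | iodoethene | C=CI | starting material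
12 | ethyl (Z)-3-iodoacrylate | CCOC(=O)/C=C\I | starting material
13 | vinyllithium (not isolated) | [Li]C=C | intermediate
14 | lithium vinyl boronate complex at the primary boron of 10 (not isolated) | [Li+].CCCCCCCCC[C@@H](B1OC(C)(C)C(C)(C)O1)C[C@@H](B1OC(C)(C)C(C)(C)O1)C[C@H](B1OC(C)(C)C(C)(C)O1)C[B-]1(C=C)OC(C)(C)C(C)(C)O1 | intermediate
15 | ethyl (2Z,5R,7S,9R,11R)-5,7,9,11-tetrakis(Bpin)icos-2-enoate | CCCCCCCCC[C@@H](B1OC(C)(C)C(C)(C)O1)C[C@@H](B1OC(C)(C)C(C)(C)O1)C[C@H](B1OC(C)(C)C(C)(C)O1)C[C@@H](B1OC(C)(C)C(C)(C)O1)C/C=C\C(=O)OCC | intermediate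
16 | ethyl (2Z,5S,7R,9R,11R)-5,7,9,11-tetrahydroxyicos-2-enoate (not isolated) | CCCCCCCCC[C@@H](O)C[C@@H](O)C[C@H](O)C[C@@H](O)C/C=C\C(=O)OCC | intermediate
17 | (6S)-6-[(2S,4R,6R)-2,4,6-trihydroxypentadecyl]-5,6-dihydro-2H-pyran-2-one | CCCCCCCCC[C@@H](O)C[C@@H](O)C[C@H](O)C[C@@H]1CC=CC(=O)O1 | target

## Step count and risks

Total step count: 7. Longest linear sequence: 6 (steps 1, 2, 4, 5, 6, 7).

The four stereocentres are set by four independent reagent- or catalyst-controlled events. Minor diastereomers are removed by chromatography at 9, 10 and 15, and this also raises the enantiomeric purity of the main isomer.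

**Step 6, the new coupling, is most at risk.**
- Vinyllithium may partly add to a secondary boron.
- Iodide may slow the cationic palladium pathway.
- Direct vinyl transfer (Suzuki type) may compete.
- The alkenylpalladium may leak from Z to E.
- Control at C5 may be only modest.

The fallback uses known chemistry only, sets out from 10 and comes back at 15. Carbenoid 7, made from 6 exactly as in step 4, is added to 10 to give the lithium boronate complex of 7 at the primary boron of 10 F1. Its 1,2-shift on warming gives (4R,6S,8R,10R)-4,6,8,10-tetrakis(Bpin)nonadec-1-ene F2. Ozonolysis (O3, CH2Cl2, −78 °C, then PPh3) gives (3R,5S,7R,9R)-3,5,7,9-tetrakis(Bpin)octadecanal F3. A Z-selective Ando-type Horner–Wadsworth–Emmons olefination with ethyl 2-(diphenoxyphosphoryl)acetate (NaH, THF, −78 °C) then gives 15. This costs two more steps.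

**Step 7 is second.** Four hindered boronates must be oxidised beside a Z-enoate. Hydroperoxide could add to the enoate, and the C7 hydroxyl could add to C3, although the 5,7-anti relationship would force the side chain axial in the bicyclic product and so disfavours this.

The fallback removes the Michael acceptor before the oxidation, sets out from 15 and comes back at 17. Reduction with i-Bu2AlH (CH2Cl2, −78 °C) gives (2Z,5R,7S,9R,11R)-5,7,9,11-tetrakis(Bpin)icos-2-en-1-ol F4. Standard H2O2/NaOH oxidation (THF, 0 °C to rt) gives (2Z,5S,7R,9R,11R)-icos-2-ene-1,5,7,9,11-pentaol F5. MnO2 (CH2Cl2–acetone, rt) oxidises only the allylic primary alcohol to (2Z,5S,7R,9R,11R)-5,7,9,11-tetrahydroxyicos-2-enal F6. This closes to (6S)-6-[(2S,4R,6R)-2,4,6-trihydroxypentadecyl]-5,6-dihydro-2H-pyran-2-ol F7, which the same reagent oxidises on to 17.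

**Step 4 is third.** Deprotonation of 6 may be incomplete, may compete with allylic lithiation, or may give a carbenoid of insufficient er, and any excess base would attack 4.

The fallback separates the stereodefining deprotonation from the C–C bond formation through an isolated chiral building block. It sets out from 6 and comes back at 7. Carbenoid 7 is quenched with Me3SnCl to give (R)-1-(trimethylstannyl)but-3-enyl 2,4,6-triisopropylbenzoate F8, which is purified and checked for er. Tin–lithium exchange (n-BuLi, Et2O, −78 °C, retention) then regenerates diamine-free 7 in exact stoichiometry. Addition of 4 leads through 8 to 9 as before.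

## Further compounds

F1 | step 6 | lithium boronate complex of 7 at the primary boron of 10 | [Li+].CCCCCCCCC[C@@H](B1OC(C)(C)C(C)(C)O1)C[C@@H](B1OC(C)(C)C(C)(C)O1)C[C@H](B1OC(C)(C)C(C)(C)O1)C[B-]1(OC(C)(C)C(C)(C)O1)[C@H](CC=C)OC(=O)c1c(C(C)C)cc(C(C)C)cc1C(C)C
F2 | step 6 | (4R,6S,8R,10R)-4,6,8,10-tetrakis(Bpin)nonadec-1-ene | CCCCCCCCC[C@@H](B1OC(C)(C)C(C)(C)O1)C[C@@H](B1OC(C)(C)C(C)(C)O1)C[C@H](B1OC(C)(C)C(C)(C)O1)C[C@@H](B1OC(C)(C)C(C)(C)O1)CC=C
F3 | step 6 | (3R,5S,7R,9R)-3,5,7,9-tetrakis(Bpin)octadecanal | CCCCCCCCC[C@@H](B1OC(C)(C)C(C)(C)O1)C[C@@H](B1OC(C)(C)C(C)(C)O1)C[C@H](B1OC(C)(C)C(C)(C)O1)C[C@@H](B1OC(C)(C)C(C)(C)O1)CC=O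
F4 | step 7 | (2Z,5R,7S,9R,11R)-5,7,9,11-tetrakis(Bpin)icos-2-en-1-ol | CCCCCCCCC[C@@H](B1OC(C)(C)C(C)(C)O1)C[C@@H](B1OC(C)(C)C(C)(C)O1)C[C@H](B1OC(C)(C)C(C)(C)O1)C[C@@H](B1OC(C)(C)C(C)(C)O1)C/C=C\CO
F5 | step 7 | (2Z,5S,7R,9R,11R)-icos-2-ene-1,5,7,9,11-pentaol | CCCCCCCCC[C@@H](O)C[C@@H](O)C[C@H](O)C[C@@H](O)C/C=C\CO
F6 | step 7 | (2Z,5S,7R,9R,11R)-5,7,9,11-tetrahydroxyicos-2-enal | CCCCCCCCC[C@@H](O)C[C@@H](O)C[C@H](O)C[C@@H](O)C/C=C\C=O
F7 | step 7 | (6S)-6-[(2S,4R,6R)-2,4,6-trihydroxypentadecyl]-5,6-dihydro-2H-pyran-2-ol (anomer mixture) | CCCCCCCCC[C@@H](O)C[C@@H](O)C[C@H](O)C[C@@H]1CC=CC(O)O1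
F8 | step 4 | (R)-1-(trimethylstannyl)but-3-enyl 2,4,6-triisopropylbenzoate | C[Sn](C)(C)[C@H](CC=C)OC(=O)c1c(C(C)C)cc(C(C)C)cc1C(C)C
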